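**Plan**

- Retrosynthetic cuts: the two tert-butyl ester C–O bonds and the C6–O acyl bond; then C6–C7 of ring B (C7 goes back to a bromomethyl group on C8 and the C6–C8 bond is restored); then C8–CH2Br, C6–C8 (Dieckmann) and C9–C10 (radical conjugate addition); last, the ring A bond of α-cyclogeranic acid.
- Enabling feature (drimane numbering): in ring B the C6 oxygen and the C12 carboxyl on C8 are separated only by the C7 methylene. This γ-keto ester is what a five-membered β-keto ester (C6 ketone bonded directly to C8) becomes when one carbon is inserted between the ketone carbon and the α-carbon.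
- Forward order: ring A by acid cyclisation of geranic acid; the five-membered ring C5–C6–C8–C9–C10 by C9–C10 radical addition and C6–C8 Dieckmann closure; ring B by one-carbon radical ring expansion; then C6 reduction, acylation and ester cleavage.
- Stereochemistry: C5 from resolved (S)-α-cyclogeranic acid; C10 by radical addition anti to the C5 ester; C9 by α-face hydrogenation of a C8=C9 hydrindenone; C8 by hydrogen transfer to the ring-expanded radical anti to the axial C10 methyl; C6 by α-face hydride delivery.

Key step: step 9

Remarks on the chemistry: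
- The target SMILES corresponds to (5S,6R,8S,9S,10S): 5α-H, 10β-CH3, 6β-acyloxy (axial), 8β-CO2H (axial), 9β-CO2H (equatorial). Drimane numbering is used for every bicyclic compound, including the hydrindanes (C6 = ketone carbon, C8 and C9 = ester-bearing carbons; C7 is absent until step 9).
- The enantiomer of 1-phenylethylamine whose salt with the (S)-acid is the less soluble diastereomer is found by trial.

**Route**

Step 1
Reactants: 1 geranic acid
Product: 2 (±)-2,6,6-trimethylcyclohex-2-ene-1-carboxylic acid (α-cyclogeranic acid)
Conditions: 85% H3PO4, PhMe, 90 °C; recrystallise from hexane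
Reagents that add atoms: none
Why: Brønsted-acid cation–olefin cyclisation, in which the tertiary cation from the distal alkene is captured by the α-carbon of the enoic acid and proton loss gives the endocyclic α-isomer, the classical entry to cyclogeranic acid.

Step 2
Reactants: 2 (±)-α-cyclogeranic acid
Product: 4 (1S)-2,6,6-trimethylcyclohex-2-ene-1-carboxylic acid, via 1-phenylethylammonium salt 3 (not isolated)
Conditions: 1-phenylethylamine (its enantiomer chosen for (S)-4), EtOAc, recrystallise; filter cake into 1 M HCl/Et2O
Reagents that add atoms: none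
Why: Classical resolution by diastereomeric salt crystallisation delivers the (S)-acid whose stereocentre becomes C5 of the target, and cold mineral acid frees it without touching the allylic α-CH.

Step 3
Reactants: 4 (S)-α-cyclogeranic acid
Product: 5 methyl (1S)-2,6,6-trimethylcyclohex-2-ene-1-carboxylate
Conditions: MeI, K2CO3, DMF, rt
Reagents that add atoms: iodomethane, CI
Why: Carboxylate O-alkylation (SN2) under a base too weak to deprotonate the allylic ester α-CH, so the C5 configuration is kept.

Step 4
Reactants: 5 methyl (S)-α-cyclogeranate; 6 di-tert-butyl fumarate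
Product: 7 di-tert-butyl 2-[(1R,2S)-2-(methoxycarbonyl)-1,3,3-trimethylcyclohexyl]butanedioate (both epimers at the succinate CH)
Conditions: Fe(acac)3 (0.3 equiv), PhSiH3 (2.5 equiv), 6 (3 equiv), EtOH/ethylene glycol 5:1, 60 °C
Reagents that add atoms: none
Why: Hydrogen-atom-transfer initiated Giese addition (reductive olefin coupling), in which Markovnikov hydrogen transfer to the trisubstituted alkene gives the tertiary C10 radical that should add to the fumarate on the ring face opposite the neighbouring C5 ester and so set quaternary C10, while C9 forms without control and is corrected in steps 6 and 7.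

Step 5
Reactants: 7 triester
Product: 8 di-tert-butyl (3aS,7aS)-3a,7,7-trimethyl-1-oxooctahydro-1H-indene-2,3-dicarboxylate (trans-fused; C3 epimers; C2 enolisable)
Conditions: KOtBu (1.5 equiv), THF, 0 °C → rt; AcOH quench
Reagents that add atoms: none
Why: Dieckmann condensation, in which only the C8 methylene enolate can reach the methyl ester in a five-membered closure, the tert-butyl esters are too poor as electrophiles to compete, and the product rests as its β-keto ester enolate, which also protects C5 from epimerisation.

Step 6
Reactants: 8 β-keto diester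
Product: 11 di-tert-butyl (3aS,7aS)-3a,7,7-trimethyl-1-oxo-3a,4,5,6,7,7a-hexahydro-1H-indene-2,3-dicarboxylate, via 2-phenylselanyl keto diester 9 (not isolated), via selenoxide 10 (not isolated)
Conditions: PhSeCl, pyridine, CH2Cl2, 0 °C; wash with 1 M HCl; 30% H2O2, CH2Cl2, 0 °C → rt
Reagents that add atoms: none
Why: α-Selenenylation of the β-keto ester enol followed by selenoxide syn-elimination toward the only β-hydrogen (C9–H) removes the C9 stereocentre, so both C9 epimers converge on one trans-fused hydrindenone and any cis-fused material from step 4 can be removed by chromatography at this point.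

Step 7
Reactants: 11 hydrindenone
Product: 12 di-tert-butyl (3S,3aS,7aS)-3a,7,7-trimethyl-1-oxooctahydro-1H-indene-2,3-dicarboxylate (single C3 epimer; 3-ester cis to the 3a-methyl; C2 enolisable and drawn trans)
Conditions: H2 (1 atm), 10% Pd/C, EtOAc, rt
Reagents that add atoms: none
Why: Heterogeneous catalytic hydrogenation should add hydrogen to the tetrasubstituted ene-dicarbonyl from the α face, opposite the angular C10 methyl (the facial preference familiar from ring D of steroidal trans-hydrindenes), which places the C9 hydrogen α and the C9 ester β.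

Step 8
Reactants: 12 β-keto diester; 13 dibromomethane
Product: 14 di-tert-butyl (2S,3R,3aS,7aS)-2-(bromomethyl)-3a,7,7-trimethyl-1-oxooctahydro-1H-indene-2,3-dicarboxylate (CH2Br α; both esters β)
Conditions: NaH (1.0 equiv), THF/HMPA, 0 °C; CH2Br2 (10 equiv), 0 → 60 °C
Reagents that add atoms: none
Why: C-Alkylation of the sodium β-keto ester enolate with excess dibromomethane is the standard preparation of ring-expansion substrates, and the electrophile should enter on the α face, anti to the C9 ester and the C10 methyl, although this centre is planarised again in step 9.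

Step 9
Reactants: 14 bromomethyl hydrindanone
Product: 15 di-tert-butyl (5S,8S,9S,10S)-6-oxodrimane-11,12-dioate (5α-H; 10β-CH3; both ester groups β)
Conditions: (Me3Si)3SiH (1.3 equiv) and AIBN (0.2 equiv) by syringe pump over 6 h, PhMe (0.01 M), 85 °C
Reagents that add atoms: none
Why: The silyl radical abstracts bromine from 14 and the primary C7 radical closes 3-exo-trig onto the C6 ketone carbonyl; the cyclopropyloxy radical then reopens by β-scission of the C6–C8 bond, so that C7 sits between C6 and C8 and the five-membered ring has become ring B, and the tertiary, ester-stabilised C8 radical is finally quenched by the silane. The closest known reaction type is the Dowd–Beckwith one-carbon ring expansion of α-halomethyl cyclic β-keto esters, run here with tris(trimethylsilyl)silane in place of a stannane. Ring B is therefore not closed directly: the only closure is the transient 3-exo-trig addition to C=O, and the six-membered ring results from the fragmentation. The one new stereocentre, C8, is set in the hydrogen transfer, where the planar radical is shielded on its β face by the syn-axial C10 methyl, so the bulky silane should deliver hydrogen from the α face and leave the C12 ester β, cis to the C9 ester. The step needs rearrangement to outrun reduction of the primary radical, which slow addition of the slower silane donor at high dilution secures, and attack on the ketone rather than on an ester carbonyl, which the much higher radical affinity of the ketone secures; cleavage of C6–C8 rather than C5–C6 follows from the stabilised tertiary radical and the release of cyclopropane and trans-hydrindanone strain. C5, C9 and C10 take no part, and the neutral medium leaves the epimerisable C5 untouched.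

Step 10
Reactants: 15 keto diester
Product: 16 di-tert-butyl (5S,6R,8S,9S,10S)-6-hydroxydrimane-11,12-dioate (6β-OH axial)
Conditions: NaBH4, CeCl3·7H2O, MeOH/THF, −40 °C; AcOH quench at −40 °C
Reagents that add atoms: none
Why: Luche-type borohydride reduction, in which the β face of the C6 carbonyl is closed by three syn-axial groups (the β-methyl on C4, the C10 methyl and the C8 ester) so that hydride enters from the α face to give the axial 6β-alcohol, while the cold buffered quench keeps the alkoxide from lactonising onto the neighbouring axial tert-butyl ester.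

Step 11
Reactants: 17 (2E,4E,6E)-octa-2,4,6-trienoic acid
Product: 18 (2E,4E,6E)-octa-2,4,6-trienoyl chloride
Conditions: (COCl)2, DMF (cat.), CH2Cl2, 0 °C → rt; concentrate, use crude
Reagents that add atoms: oxalyl chloride, O=C(Cl)C(=O)Cl
Why: Acid chloride formation through the Vilsmeier chloroiminium catalyst is mild enough to leave the triene geometry intact.

Step 12
Reactants: 16 hydroxy diester; 18 trienoyl chloride
Product: 19 di-tert-butyl (5S,6R,8S,9S,10S)-6-[(2E,4E,6E)-octa-2,4,6-trienoyloxy]drimane-11,12-dioate
Conditions: 18 (3 equiv), pyridine, DMAP (0.5 equiv), CH2Cl2, 0 °C → rt, dark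
Reagents that add atoms: none
Why: DMAP-catalysed acylation through the acylpyridinium ion esterifies the axial secondary alcohol with retention at C6, and pyridine instead of a trialkylamine avoids vinylogous ketene formation and deconjugation of the trienoyl unit.

Step 13
Reactants: 19 trienoate diester
Product: 20 (5S,6R,8S,9S,10S)-6-[(2E,4E,6E)-octa-2,4,6-trienoyloxy]drimane-11,12-dioic acid (CNP0462207.1)
Conditions: CF3CO2H/CH2Cl2 1:4, 0 °C → rt, dark
Reagents that add atoms: none
Why: Acidolysis of the tert-butyl esters by alkyl–oxygen cleavage with loss of isobutene frees both carboxylic acids without touching the secondary trienoate or the C8 and C9 centres, which cannot enolise under these conditions.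

**Compound list**

1 | geranic acid, (2E)-3,7-dimethylocta-2,6-dienoic acid | CC(C)=CCC/C(C)=C/C(=O)O | starting material
2 | (±)-2,6,6-trimethylcyclohex-2-ene-1-carboxylic acid | CC1=CCCC(C)(C)C1C(=O)O | intermediate
3 | 1-phenylethylammonium (1S)-2,6,6-trimethylcyclohex-2-ene-1-carboxylate, the single amine enantiomer drawn without its configuration | CC1=CCCC(C)(C)[C@@H]1C(=O)[O-].CC([NH3+])c1ccccc1 | intermediate
4 | (1S)-2,6,6-trimethylcyclohex-2-ene-1-carboxylic acid | CC1=CCCC(C)(C)[C@@H]1C(=O)O | intermediate
5 | methyl (1S)-2,6,6-trimethylcyclohex-2-ene-1-carboxylate | CC1=CCCC(C)(C)[C@@H]1C(=O)OC | intermediate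
6 | di-tert-butyl fumarate | CC(C)(C)OC(=O)/C=C/C(=O)OC(C)(C)C | starting material
7 | di-tert-butyl 2-[(1R,2S)-2-(methoxycarbonyl)-1,3,3-trimethylcyclohexyl]butanedioate, epimers at the succinate CH | CC(C)(C)OC(=O)CC(C(=O)OC(C)(C)C)[C@@]1(C)CCCC(C)(C)[C@@H]1C(=O)OC | intermediate
8 | di-tert-butyl (3aS,7aS)-3a,7,7-trimethyl-1-oxooctahydro-1H-indene-2,3-dicarboxylate, trans-fused, C3 epimers | O=C1C(C(=O)OC(C)(C)C)C(C(=O)OC(C)(C)C)[C@@]2(C)CCCC(C)(C)[C@H]12 | intermediate
9 | di-tert-butyl (3aS,7aS)-3a,7,7-trimethyl-1-oxo-2-(phenylselanyl)octahydro-1H-indene-2,3-dicarboxylate | O=C1C([Se]c3ccccc3)(C(=O)OC(C)(C)C)C(C(=O)OC(C)(C)C)[C@@]2(C)CCCC(C)(C)[C@H]12 | intermediate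
10 | selenoxide of 9 | O=C1C([Se](=O)c3ccccc3)(C(=O)OC(C)(C)C)C(C(=O)OC(C)(C)C)[C@@]2(C)CCCC(C)(C)[C@H]12 | intermediate
11 | di-tert-butyl (3aS,7aS)-3a,7,7-trimethyl-1-oxo-3a,4,5,6,7,7a-hexahydro-1H-indene-2,3-dicarboxylate | O=C1C(C(=O)OC(C)(C)C)=C(C(=O)OC(C)(C)C)[C@@]2(C)CCCC(C)(C)[C@H]12 | intermediate
12 | di-tert-butyl (3S,3aS,7aS)-3a,7,7-trimethyl-1-oxooctahydro-1H-indene-2,3-dicarboxylate, 3-ester cis to the 3a-methyl, C2 drawn trans to it | O=C1[C@@H](C(=O)OC(C)(C)C)[C@H](C(=O)OC(C)(C)C)[C@@]2(C)CCCC(C)(C)[C@H]12 | intermediate
13 | dibromomethane | BrCBr | starting material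
14 | di-tert-butyl (2S,3R,3aS,7aS)-2-(bromomethyl)-3a,7,7-trimethyl-1-oxooctahydro-1H-indene-2,3-dicarboxylate | O=C1[C@](CBr)(C(=O)OC(C)(C)C)[C@H](C(=O)OC(C)(C)C)[C@@]2(C)CCCC(C)(C)[C@H]12 | intermediate
15 | di-tert-butyl (5S,8S,9S,10S)-6-oxodrimane-11,12-dioate | O=C1C[C@H](C(=O)OC(C)(C)C)[C@H](C(=O)OC(C)(C)C)[C@@]2(C)CCCC(C)(C)[C@H]12 | intermediate
16 | di-tert-butyl (5S,6R,8S,9S,10S)-6-hydroxydrimane-11,12-dioate | O[C@@H]1C[C@H](C(=O)OC(C)(C)C)[C@H](C(=O)OC(C)(C)C)[C@@]2(C)CCCC(C)(C)[C@H]12 | intermediate
17 | (2E,4E,6E)-octa-2,4,6-trienoic acid | C/C=C/C=C/C=C/C(=O)O | starting material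
18 | (2E,4E,6E)-octa-2,4,6-trienoyl chloride | C/C=C/C=C/C=C/C(=O)Cl | intermediate
19 | di-tert-butyl (5S,6R,8S,9S,10S)-6-[(2E,4E,6E)-octa-2,4,6-trienoyloxy]drimane-11,12-dioate | C/C=C/C=C/C=C/C(=O)O[C@@H]1C[C@H](C(=O)OC(C)(C)C)[C@H](C(=O)OC(C)(C)C)[C@@]2(C)CCCC(C)(C)[C@H]12 | intermediate
20 | (5S,6R,8S,9S,10S)-6-[(2E,4E,6E)-octa-2,4,6-trienoyloxy]drimane-11,12-dioic acid | C/C=C/C=C/C=C/C(=O)O[C@@H]1C[C@H](C(=O)O)[C@H](C(=O)O)[C@@]2(C)CCCC(C)(C)[C@H]12 | target

**Summary**

Total step count: 13. Longest linear sequence: 12 steps (steps 1 to 10, 12 and 13, from geranic acid); step 11 is a one-step side branch.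

Steps most likely to fail:

Step 4. Hydrogen transfer from the iron hydride to the fumarate, and premature reduction of the crowded tertiary radical, may outrun C–C bond formation. Fallback: generate the same radical without a metal hydride. Setting out from 5, Mukaiyama hydration (Co(acac)2, PhSiH3, O2, THF) would give the tertiary alcohol methyl (1S)-2-hydroxy-2,6,6-trimethylcyclohexane-1-carboxylate F1. Acylation with methyl chlorooxoacetate (Et3N, DMAP, CH2Cl2) would give the mixed oxalate methyl (1S)-2-[(methoxyoxalyl)oxy]-2,6,6-trimethylcyclohexane-1-carboxylate F2. Selective saponification of the oxalate methyl ester (CsOH, THF/H2O) would give the cesium oxalate cesium 2-{[(2S)-2-(methoxycarbonyl)-1,3,3-trimethylcyclohexyl]oxy}-2-oxoacetate F3. Visible-light photoredox decarboxylation (Ir[dF(CF3)ppy]2(dtbbpy)PF6, blue LEDs, DME/DMF, H2O) in the presence of 6 releases the C10 radical for the same Giese addition and returns to the route at 7.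

Step 9. Hydrogen transfer to the C8 radical may occur from both faces, axial β delivery giving the trans-diester. Fallback: set C8 by hydrogenation instead. Setting out from 14, the ring expansion is run as before and the crude mixture of 15 and its C8 epimer di-tert-butyl (5S,8R,9S,10S)-6-oxodrimane-11,12-dioate F4 is dehydrogenated with IBX (DMSO/PhF, 70 °C). Only C7–C8 can be desaturated, since C5 has no β-hydrogen, so both epimers should give di-tert-butyl (5S,9R,10S)-6-oxodrim-7-ene-11,12-dioate F5. Hydrogenation (H2, 10% Pd/C, EtOAc) from the α face, opposite the C10 methyl, places the C8 hydrogen α and comes back to the route at 15.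

Step 12. Acyl transfer to the axial 6β-hydroxyl, flanked by three syn-axial groups, may be too slow, so that the trienoyl chloride is lost to ketene formation and oligomerisation first. Fallback: attach a small acyl group and build the triene afterwards. Setting out from 16, bromoacetyl bromide (pyridine, CH2Cl2, −20 °C) would give di-tert-butyl (5S,6R,8S,9S,10S)-6-(bromoacetoxy)drimane-11,12-dioate F6. Arbuzov reaction with P(OEt)3 (100 °C) would give di-tert-butyl (5S,6R,8S,9S,10S)-6-[(diethoxyphosphoryl)acetoxy]drimane-11,12-dioate F7. Horner–Wadsworth–Emmons olefination with (2E,4E)-hexa-2,4-dienal under Masamune–Roush conditions (LiCl, DBU, MeCN) forms the 2E alkene and returns to the route at 19.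

**Further compounds**

F1 | step 4 | methyl (1S)-2-hydroxy-2,6,6-trimethylcyclohexane-1-carboxylate (C2 epimers) | CC1(O)CCCC(C)(C)[C@@H]1C(=O)OC
F2 | step 4 | methyl (1S)-2-[(methoxyoxalyl)oxy]-2,6,6-trimethylcyclohexane-1-carboxylate | COC(=O)C(=O)OC1(C)CCCC(C)(C)[C@@H]1C(=O)OC
F3 | step 4 | cesium 2-{[(2S)-2-(methoxycarbonyl)-1,3,3-trimethylcyclohexyl]oxy}-2-oxoacetate | [Cs+].[O-]C(=O)C(=O)OC1(C)CCCC(C)(C)[C@@H]1C(=O)OC
F4 | step 9 | di-tert-butyl (5S,8R,9S,10S)-6-oxodrimane-11,12-dioate | O=C1C[C@@H](C(=O)OC(C)(C)C)[C@H](C(=O)OC(C)(C)C)[C@@]2(C)CCCC(C)(C)[C@H]12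
F5 | step 9 | di-tert-butyl (5S,9R,10S)-6-oxodrim-7-ene-11,12-dioate | O=C1C=C(C(=O)OC(C)(C)C)[C@H](C(=O)OC(C)(C)C)[C@@]2(C)CCCC(C)(C)[C@H]12
F6 | step 12 | di-tert-butyl (5S,6R,8S,9S,10S)-6-(bromoacetoxy)drimane-11,12-dioate | BrCC(=O)O[C@@H]1C[C@H](C(=O)OC(C)(C)C)[C@H](C(=O)OC(C)(C)C)[C@@]2(C)CCCC(C)(C)[C@H]12
F7 | step 12 | di-tert-butyl (5S,6R,8S,9S,10S)-6-[(diethoxyphosphoryl)acetoxy]drimane-11,12-dioate | CCOP(=O)(OCC)CC(=O)O[C@@H]1C[C@H](C(=O)OC(C)(C)C)[C@H](C(=O)OC(C)(C)C)[C@@]2(C)CCCC(C)(C)[C@H]12
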